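## Retrosynthetic overview

1. Prostanoid numbering is used: C1 ester carbon, C4 acetoxy carbinol, C5=C6 (Z), C7=C8 (E, exocyclic), ring A = cyclopentenone C8–C12 with the C9 ketone and the C12 acetoxy centre, C13–C20 the Z,Z-dienyl chain. The last bond made is the diene σ-bond C6–C7: a Z-alkenyldifluoroborane (C1–C6, C4 acetate in place) is joined to a ring A acetoxymethylidene ketone (C7–C20, C12 acetate in place) by a transition-metal-free conjugate addition–elimination that gives the target directly.
2. Enabling feature: ring A locks the exocyclic enone O=C9–C8=C7 s-cis and the endocyclic enone O=C9–C10=C11 s-trans, and C8 carries no hydrogen. Boron bound at the C9 oxygen can therefore hand C6 to C7, and only to C7, through a six-membered transition state, after which the C7 acetate leaves and C7=C8 is restored.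
3. Ester half: C4 is set by asymmetric transfer hydrogenation of a silyl ynone, the 5Z geometry by rhodium-catalysed trans-hydroboration of the terminal alkyne; the boronate is then converted into the trifluoroborate.
4. Ring half: the stereocentre of (S)-4-silyloxycyclopentenone steers a 1,2-propargylation (sets C12) and is then oxidised away to the C9 ketone. The chain is completed by alkyne coupling and semi-hydrogenation, C7 is added by formylation, and one acetylation installs both the C12 acetate and the C7 leaving group.
5. Order of ring formation: no ring is formed in the route; the single carbocycle (ring A) is carried through from the commercial cyclopentenone.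

Key step: step 14

Remark on the chemistry: organometallic 1,2-addition to (S)-4-silyloxycyclopent-2-enone is assumed to occur anti to the silyloxy group, as is usual for 4-substituted cyclopentenones; aqueous work-up is implied after each step.

## Route

Step 1
Reactants: 1 methyl 4-chloro-4-oxobutanoate; 2 bis(trimethylsilyl)acetylene
Product: 3 methyl 4-oxo-6-(trimethylsilyl)hex-5-ynoate
Conditions: AlCl3, CH2Cl2, 0 °C
Reagents that add atoms: none
Why: Friedel–Crafts-type acylation of an alkynylsilane (ipso substitution through a β-silyl vinyl cation) is the standard entry to silyl ynones and stops after one acylation.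

Step 2
Reactants: 3 methyl 4-oxo-6-(trimethylsilyl)hex-5-ynoate
Product: 4 methyl (4R)-4-hydroxy-6-(trimethylsilyl)hex-5-ynoate
Conditions: Ru(p-cymene)[(R,R)-TsNCHPhCHPhNH] (1 mol%), iPrOH, rt
Reagents that add atoms: none
Why: Noyori asymmetric transfer hydrogenation of an alkynyl ketone, in which the catalyst sets C4 and the (R,R) ligand, with the alkynyl group in the place of the aryl group of the usual model, should give the R carbinol, while the neutral medium keeps the γ-hydroxy ester from lactonising before step 3.

Step 3
Reactants: 4 methyl (4R)-4-hydroxy-6-(trimethylsilyl)hex-5-ynoate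
Product: 5 methyl (4R)-4-acetoxy-6-(trimethylsilyl)hex-5-ynoate
Conditions: Ac2O, pyridine, DMAP (cat.), CH2Cl2, 0 °C
Reagents that add atoms: acetic anhydride, CC(=O)OC(C)=O
Why: DMAP-catalysed O-acylation installs the C4 acetate of the target, blocks γ-lactone formation and does not touch the stereocentre.

Step 4
Reactants: 5 methyl (4R)-4-acetoxy-6-(trimethylsilyl)hex-5-ynoate
Product: 6 methyl (4R)-4-acetoxyhex-5-ynoate
Conditions: TBAF, AcOH, THF, 0 °C
Reagents that add atoms: none
Why: Fluoride-induced protodesilylation of the alkynylsilane, buffered with acetic acid so that neither the acetate nor the methyl ester is cleaved, frees the terminal alkyne needed for step 5.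

Step 5
Reactants: 6 methyl (4R)-4-acetoxyhex-5-ynoate
Product: 7 methyl (4R,5Z)-4-acetoxy-6-(4,4,5,5-tetramethyl-1,3,2-dioxaborolan-2-yl)hex-5-enoate
Conditions: pinacolborane, [Rh(cod)Cl]2 (1.5 mol%), P(iPr)3 (6 mol%), Et3N, cyclohexane, rt
Reagents that add atoms: pinacolborane, CC1(C)OBOC1(C)C
Why: Rhodium-catalysed trans-hydroboration of a terminal alkyne, which runs through a rhodium vinylidene and places boron on the terminal carbon cis to the chain, should give the Z alkenylboronate with the C5=C6 geometry of the target, C4 being a spectator.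

Step 6
Reactants: 7 methyl (4R,5Z)-4-acetoxy-6-(4,4,5,5-tetramethyl-1,3,2-dioxaborolan-2-yl)hex-5-enoate
Product: 8 potassium [(1Z,3R)-3-acetoxy-6-methoxy-6-oxohex-1-en-1-yl]trifluoroborate
Conditions: KHF2, MeOH/H2O, rt
Reagents that add atoms: potassium hydrogen difluoride, F.[F-].[K+]
Why: Exchange of the pinacol ester for fluoride with KHF2 proceeds with retention of the alkene geometry and gives a storable salt from which the Lewis acidic difluoroborane of step 14 can be released.

Step 7
Reactants: 9 (4S)-4-[(tert-butyldimethylsilyl)oxy]cyclopent-2-en-1-one; 10 propargyl bromide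
Product: 12 (1R,4S)-4-[(tert-butyldimethylsilyl)oxy]-1-(prop-2-yn-1-yl)cyclopent-2-en-1-ol, via allenylzinc bromide 11 (not isolated)
Conditions: Zn dust, THF, 0 °C
Reagents that add atoms: none
Why: Barbier propargylation, in which allenylzinc bromide 11 adds 1,2 to the ketone through a cyclic SE2′ transition state to give the homopropargylic alcohol and attack anti to the silyloxy group sets the tertiary carbinol centre (1R, later C12); the minor syn adduct has to be removed by chromatography here because step 11 would turn it into the enantiomer of 17.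

Step 8
Reactants: 12 (1R,4S)-4-[(tert-butyldimethylsilyl)oxy]-1-(prop-2-yn-1-yl)cyclopent-2-en-1-ol; 13 1-bromopent-2-yne
Product: 14 (1R,4S)-4-[(tert-butyldimethylsilyl)oxy]-1-(octa-2,5-diyn-1-yl)cyclopent-2-en-1-ol
Conditions: CuI (cat.), Cs2CO3, DMF, rt
Reagents that add atoms: none
Why: Copper-mediated coupling of a terminal alkyne with a propargylic bromide (SN2 alkylation of the copper acetylide) is the standard construction of skipped diynes and tolerates the free tertiary alcohol and the silyl ether.

Step 9
Reactants: 14 (1R,4S)-4-[(tert-butyldimethylsilyl)oxy]-1-(octa-2,5-diyn-1-yl)cyclopent-2-en-1-ol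
Product: 15 (1R,4S)-4-[(tert-butyldimethylsilyl)oxy]-1-[(2Z,5Z)-octa-2,5-dien-1-yl]cyclopent-2-en-1-ol
Conditions: H2 (1 atm), Ni(OAc)2/NaBH4 (Ni2B formed in situ, cat.), ethylenediamine, EtOH, rt
Reagents that add atoms: none
Why: Semi-hydrogenation over amine-poisoned nickel boride delivers hydrogen syn to each alkyne and stops at the alkene stage, giving both Z double bonds of the skipped diene while the hindered ring alkene and the silyl ether are left alone.

Step 10
Reactants: 15 (1R,4S)-4-[(tert-butyldimethylsilyl)oxy]-1-[(2Z,5Z)-octa-2,5-dien-1-yl]cyclopent-2-en-1-ol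
Product: 16 (1R,4S)-1-[(2Z,5Z)-octa-2,5-dien-1-yl]cyclopent-2-ene-1,4-diol
Conditions: TBAF, THF, 0 °C to rt
Reagents that add atoms: none
Why: Fluoride-mediated silyl ether cleavage liberates the secondary allylic alcohol without affecting the skipped diene or the tertiary alcohol.

Step 11
Reactants: 16 (1R,4S)-1-[(2Z,5Z)-octa-2,5-dien-1-yl]cyclopent-2-ene-1,4-diol
Product: 17 (4R)-4-hydroxy-4-[(2Z,5Z)-octa-2,5-dien-1-yl]cyclopent-2-en-1-one
Conditions: MnO2 (activated), CH2Cl2, rt
Reagents that add atoms: none
Why: Activated MnO2 oxidises only the secondary allylic alcohol, so the relay carbinol becomes the C9 ketone, the tertiary alcohol cannot react, and the stereocentre that directed step 7 is erased, leaving the tertiary centre as the only one in ring A.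

Step 12
Reactants: 17 (4R)-4-hydroxy-4-[(2Z,5Z)-octa-2,5-dien-1-yl]cyclopent-2-en-1-one; 18 2,2,2-trifluoroethyl formate
Product: 20 (4S,5Z)-4-hydroxy-5-(hydroxymethylidene)-4-[(2Z,5Z)-octa-2,5-dien-1-yl]cyclopent-2-en-1-one, via dilithium dienolate 19 (not isolated)
Conditions: LiN(iPr)2 (2.2 equiv), THF, −78 °C; then 18, −78 °C; AcOH quench
Reagents that add atoms: none
Why: Crossed Claisen formylation, in which the first equivalent of base forms the alkoxide and the second removes an α′ proton to give the cross-conjugated dienolate 19, which is C-formylated by the activated formate and tautomerises to the hydrogen-bonded hydroxymethylidene ketone; the β-oxido group is not expelled because that would create a cyclopentadienone (the descriptor of the carbinol centre changes from R to S only because C8 gains priority).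

Step 13
Reactants: 20 (4S,5Z)-4-hydroxy-5-(hydroxymethylidene)-4-[(2Z,5Z)-octa-2,5-dien-1-yl]cyclopent-2-en-1-one
Product: 21 (E)-[(5S)-5-acetoxy-5-[(2Z,5Z)-octa-2,5-dien-1-yl]-2-oxocyclopent-3-en-1-ylidene]methyl acetate
Conditions: Ac2O (excess), Et3N, DMAP (cat.), CH2Cl2, 0 °C to rt
Reagents that add atoms: acetic anhydride, CC(=O)OC(C)=O
Why: DMAP-catalysed acylation converts the acidic enol into the enol acetate (a vinylogous anhydride, the leaving group for step 14) and the tertiary alcohol into the C12 acetate of the target in one operation; the enol acetate is expected to be E, but its geometry is irrelevant for step 14.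

Step 14
Reactants: 21 (E)-[(5S)-5-acetoxy-5-[(2Z,5Z)-octa-2,5-dien-1-yl]-2-oxocyclopent-3-en-1-ylidene]methyl acetate; 8 potassium [(1Z,3R)-3-acetoxy-6-methoxy-6-oxohex-1-en-1-yl]trifluoroborate
Product: 24 methyl (4R,5Z,7E)-4-acetoxy-7-[(5S)-5-acetoxy-5-[(2Z,5Z)-octa-2,5-dien-1-yl]-2-oxocyclopent-3-en-1-ylidene]hept-5-enoate (the target), via alkenyldifluoroborane 22 (not isolated), via boron enolate 23 (not isolated)
Conditions: 8, BF3·OEt2 (1.05 equiv), 4 Å MS, CH2Cl2/MeCN, −40 °C; then 21, −40 to 0 °C; pH 7 buffer
Reagents that add atoms: none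
Why: Proposed new method: BF3·OEt2 abstracts fluoride from 8 to give the Lewis acidic Z-alkenyldifluoroborane 22, whose boron binds the C9 carbonyl oxygen of 21 and hands C6 to C7 through a closed six-membered transition state (B, O, C9, C8, C7, C6); the resulting boron enolate 23 then expels the C7 acetate as AcOBF2 and restores C7=C8, so that the whole event is a conjugate addition–elimination without transition metal or base. The closest known reaction types are the addition–elimination of B-alkenyl-9-borabicyclononanes to β-methoxyvinyl ketones, which gives 2,4-dienones, and the BF3-promoted 1,4-addition of alkenylboronic esters to s-cis enones; what is new is the pairing of an alkenyldifluoroborane with a β-acyloxy enone (vinylogous anhydride) on a cross-conjugated cyclopentenone. No ring is closed and no stereocentre is made: C4 and C12 are spectators, the 5Z geometry is carried over because boron-to-carbon alkenyl migration is stereoretentive, and the 7E geometry is set in the elimination from 23, where the dienyl group avoids the boron-bearing C9 oxygen (allylic strain) and turns toward C12, which is also the more stable arrangement, so that the E/Z composition of 21 does not matter. The site selectivity that is needed (C7, not C11) is secured by ring A, which holds O=C9–C8=C7 s-cis and O=C9–C10=C11 s-trans so that only C7 lies within reach of the cyclic transfer, and by the acetoxy group, which makes C7 the most electrophilic carbon. Loss of the C7 acetate and not of the C12 acetate from 23 is secured because the latter would create an antiaromatic cyclopentadienone, and single transfer is secured by the stoichiometry and by the lower electrophilicity and greater hindrance of C7 in the product.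

## Compound list

1 | methyl 4-chloro-4-oxobutanoate | COC(=O)CCC(=O)Cl | starting material
2 | bis(trimethylsilyl)acetylene | C[Si](C)(C)C#C[Si](C)(C)C | starting material
3 | methyl 4-oxo-6-(trimethylsilyl)hex-5-ynoate | COC(=O)CCC(=O)C#C[Si](C)(C)C | intermediate
4 | methyl (4R)-4-hydroxy-6-(trimethylsilyl)hex-5-ynoate | COC(=O)CC[C@@H](O)C#C[Si](C)(C)C | intermediate
5 | methyl (4R)-4-acetoxy-6-(trimethylsilyl)hex-5-ynoate | COC(=O)CC[C@@H](OC(C)=O)C#C[Si](C)(C)C | intermediate
6 | methyl (4R)-4-acetoxyhex-5-ynoate | COC(=O)CC[C@@H](OC(C)=O)C#C | intermediate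
7 | methyl (4R,5Z)-4-acetoxy-6-(4,4,5,5-tetramethyl-1,3,2-dioxaborolan-2-yl)hex-5-enoate | COC(=O)CC[C@@H](OC(C)=O)/C=C\B1OC(C)(C)C(C)(C)O1 | intermediate
8 | potassium [(1Z,3R)-3-acetoxy-6-methoxy-6-oxohex-1-en-1-yl]trifluoroborate | COC(=O)CC[C@@H](OC(C)=O)/C=C\[B-](F)(F)F.[K+] | intermediate
9 | (4S)-4-[(tert-butyldimethylsilyl)oxy]cyclopent-2-en-1-one | O=C1C=C[C@@H](O[Si](C)(C)C(C)(C)C)C1 | starting material
10 | propargyl bromide (3-bromoprop-1-yne) | C#CCBr | starting material
11 | allenylzinc bromide | C=C=C[Zn]Br | intermediate (not isolated)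
12 | (1R,4S)-4-[(tert-butyldimethylsilyl)oxy]-1-(prop-2-yn-1-yl)cyclopent-2-en-1-ol | C#CC[C@]1(O)C=C[C@@H](O[Si](C)(C)C(C)(C)C)C1 | intermediate
13 | 1-bromopent-2-yne | CCC#CCBr | starting material
14 | (1R,4S)-4-[(tert-butyldimethylsilyl)oxy]-1-(octa-2,5-diyn-1-yl)cyclopent-2-en-1-ol | CCC#CCC#CC[C@]1(O)C=C[C@@H](O[Si](C)(C)C(C)(C)C)C1 | intermediate
15 | (1R,4S)-4-[(tert-butyldimethylsilyl)oxy]-1-[(2Z,5Z)-octa-2,5-dien-1-yl]cyclopent-2-en-1-ol | CC/C=C\C/C=C\C[C@]1(O)C=C[C@@H](O[Si](C)(C)C(C)(C)C)C1 | intermediate
16 | (1R,4S)-1-[(2Z,5Z)-octa-2,5-dien-1-yl]cyclopent-2-ene-1,4-diol | CC/C=C\C/C=C\C[C@]1(O)C=C[C@@H](O)C1 | intermediate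
17 | (4R)-4-hydroxy-4-[(2Z,5Z)-octa-2,5-dien-1-yl]cyclopent-2-en-1-one | CC/C=C\C/C=C\C[C@]1(O)C=CC(=O)C1 | intermediate
18 | 2,2,2-trifluoroethyl formate | O=COCC(F)(F)F | starting material
19 | dilithium alkoxide dienolate of 17 | CC/C=C\C/C=C\C[C@]1(O[Li])C=CC(O[Li])=C1 | intermediate (not isolated)
20 | (4S,5Z)-4-hydroxy-5-(hydroxymethylidene)-4-[(2Z,5Z)-octa-2,5-dien-1-yl]cyclopent-2-en-1-one | CC/C=C\C/C=C\C[C@]1(O)C=CC(=O)/C1=C\O | intermediate
21 | (E)-[(5S)-5-acetoxy-5-[(2Z,5Z)-octa-2,5-dien-1-yl]-2-oxocyclopent-3-en-1-ylidene]methyl acetate | CC/C=C\C/C=C\C[C@]1(OC(C)=O)C=CC(=O)/C1=C/OC(C)=O | intermediate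
22 | methyl (4R,5Z)-4-acetoxy-6-(difluoroboranyl)hex-5-enoate | COC(=O)CC[C@@H](OC(C)=O)/C=C\B(F)F | intermediate (not isolated)
23 | difluoroboron enolate formed by alkenyl transfer to C7 of 21 (C7 configuration undefined) | CC/C=C\C/C=C\C[C@]1(OC(C)=O)C=CC(OB(F)F)=C1C(OC(C)=O)/C=C\[C@@H](CCC(=O)OC)OC(C)=O | intermediate (not isolated)
24 | methyl (4R,5Z,7E)-4-acetoxy-7-[(5S)-5-acetoxy-5-[(2Z,5Z)-octa-2,5-dien-1-yl]-2-oxocyclopent-3-en-1-ylidene]hept-5-enoate | CC/C=C\C/C=C\C[C@]1(OC(C)=O)C=CC(=O)/C1=C/C=C\[C@@H](CCC(=O)OC)OC(C)=O | target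

## Step count and risks

Total steps: 14. Longest linear sequence: 8 steps (steps 7 to 14, from compound 9).

Steps most likely to fail:

1. Step 14 (carries the label). The alkenyl group may be transferred through an open, non-cyclic pathway with erosion of the 5Z geometry. The Lewis acid may isomerise the product dienone from 5Z to 5E. A second alkenyl group may add to the product, or the difluoroborane may be protodeboronated before transfer. Fallback by known chemistry: it sets out from 20 and 7. Selective O-sulfonylation of the acidic enol of 20 (PhNTf2, Et3N, CH2Cl2, 0 °C; non-chelating amine base for the E isomer) should give (4S,5E)-4-hydroxy-4-[(2Z,5Z)-octa-2,5-dien-1-yl]-5-{[(trifluoromethanesulfonyl)oxy]methylidene}cyclopent-2-en-1-one F1. Suzuki–Miyaura coupling of this β-triflyloxy enone with 7 (Pd(PPh3)4, aqueous K3PO4, THF, rt; both alkene geometries retained, zerovalent palladium inserting into the C–O bond far faster than into the secondary allylic acetate) should give methyl (4R,5Z,7E)-4-acetoxy-7-[(5S)-5-hydroxy-5-[(2Z,5Z)-octa-2,5-dien-1-yl]-2-oxocyclopent-3-en-1-ylidene]hept-5-enoate F2. Acetylation of the tertiary alcohol (Ac2O, DMAP, Et3N, CH2Cl2) comes back to the route at 24.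

2. Step 5. The rhodium hydride may isomerise the Z alkenylboronate to the E isomer, or vinylidene formation may be slow next to the acetoxy-bearing carbon, so that ordinary syn-hydroboration competes. Fallback: it sets out from 6. Iodination of the terminal alkyne (N-iodosuccinimide, AgNO3 cat., acetone) should give methyl (4R)-4-acetoxy-6-iodohex-5-ynoate F3. Diimide reduction (2-nitrobenzenesulfonyl hydrazide, Et3N, THF/iPrOH), which adds hydrogen syn, should give methyl (4R,5Z)-4-acetoxy-6-iodohex-5-enoate F4. Stereoretentive Miyaura borylation (bis(pinacolato)diboron, PdCl2(dppf), KOPh, toluene, 50 °C) comes back to the route at 7.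

3. Step 12. The β-oxido ketone may open by retro-aldol cleavage before the α′ proton is removed, or the enolate may be formylated on oxygen in place of carbon. Fallback: it sets out from 17. Aminomethylenation under neutral conditions with tert-butoxybis(dimethylamino)methane (toluene, 50 °C), which needs no preformed enolate, should give (4S,5E)-5-[(dimethylamino)methylidene]-4-hydroxy-4-[(2Z,5Z)-octa-2,5-dien-1-yl]cyclopent-2-en-1-one F5. Mild acid hydrolysis of this enaminone (aqueous oxalic acid, THF, 0 °C) comes back to the route at 20.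

Further compounds
F1 | step 14 | (4S,5E)-4-hydroxy-4-[(2Z,5Z)-octa-2,5-dien-1-yl]-5-{[(trifluoromethanesulfonyl)oxy]methylidene}cyclopent-2-en-1-one | CC/C=C\C/C=C\C[C@]1(O)C=CC(=O)/C1=C/OS(=O)(=O)C(F)(F)F
F2 | step 14 | methyl (4R,5Z,7E)-4-acetoxy-7-[(5S)-5-hydroxy-5-[(2Z,5Z)-octa-2,5-dien-1-yl]-2-oxocyclopent-3-en-1-ylidene]hept-5-enoate | CC/C=C\C/C=C\C[C@]1(O)C=CC(=O)/C1=C/C=C\[C@@H](CCC(=O)OC)OC(C)=O
F3 | step 5 | methyl (4R)-4-acetoxy-6-iodohex-5-ynoate | COC(=O)CC[C@@H](OC(C)=O)C#CI
F4 | step 5 | methyl (4R,5Z)-4-acetoxy-6-iodohex-5-enoate | COC(=O)CC[C@@H](OC(C)=O)/C=C\I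
F5 | step 12 | (4S,5E)-5-[(dimethylamino)methylidene]-4-hydroxy-4-[(2Z,5Z)-octa-2,5-dien-1-yl]cyclopent-2-en-1-one | CC/C=C\C/C=C\C[C@]1(O)C=CC(=O)/C1=C/N(C)C
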